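**Plan**

1. Retrosynthesis: the dihydropyran ring (ring B) is cut at C3–C4 and O1–C2 in one retro-[4+2], giving an o-quinone methide on ring A and the C14 triene ester 8. Ester 8 is then cut at its C2=C3 alkene (Z-olefination), at the C–C bond made by a Claisen rearrangement, and at a carbinol C–C bond (Grignard).
2. Enabling feature: C4 is a benzylic CH2 ortho to the phenolic O1 of ring A, so O1–C8a–C4a–C4 is a latent o-quinone methide heterodiene. C2 (methyl plus chain, fully substituted) beside an unsubstituted C3 is the imprint of a 1,1-disubstituted alkene. The C7 oxygen, para to C4, is carried as a pivalate so that only the ortho-quinone methide can form.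
3. Forward: the chain is built first (Grignard addition, Johnson–Claisen, partial reduction, Still–Gennari) and the arene partner in two steps from the purchased ring A aldehyde. Ring B is the only ring made, in the convergent step 7, and one saponification then removes the pivalate and the ethyl ester.
4. Stereochemistry: C2 (R) comes from catalyst-controlled enantioface selection at the alkene in the [4+2]. The 6E alkene comes from the chair Claisen transition state and the 2Z alkene from the kinetic Still–Gennari elimination.

Key step: step 7

Remark 1: the sense of induction of the chiral acid in step 7 cannot be derived with certainty; the route is written for the catalyst enantiomer that gives the 2R adduct, to be identified by a first run.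
Remark 2: compounds 1, 2 and 9, triethyl orthoacetate and ethyl 2-[bis(2,2,2-trifluoroethoxy)phosphoryl]propanoate are taken as commercial.
Catalyst of step 7: the imidodiphosphorimidate HN[P(=NSO2CF3)(O2Ar*)]2, where O2Ar* is 3,3'-bis[3,5-bis(trifluoromethyl)phenyl]-1,1'-binaphthalene-2,2'-diolate ("IDPi acid").

**Route**

Step 1
Reactants: 1 4-bromo-2-methylbut-1-ene; 2 2-methylprop-2-enal (methacrolein)
Product: 4 2,6-dimethylhepta-1,6-dien-3-ol (racemic), via (3-methylbut-3-en-1-yl)magnesium bromide 3 (not isolated)
Conditions: Mg, I2 (cat.), THF, rt → 40 °C; then 2, −78 → 0 °C; aq. NH4Cl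
Reagents that add atoms: none
Why: Grignard formation from the primary homoallylic bromide and 1,2-addition to the enal carbonyl (Grignard addition) should give the allylic alcohol, whose racemic carbinol centre is erased in step 2.

Step 2
Reactants: 4 2,6-dimethylhepta-1,6-dien-3-ol
Product: 6 ethyl (4E)-4,8-dimethylnona-4,8-dienoate, via mixed ketene acetal 5 (not isolated)
Conditions: MeC(OEt)3 (6 equiv), EtCO2H (cat.), 140 °C, EtOH distilled off
Reagents that add atoms: triethyl orthoacetate, CCOC(C)(OCC)OCC
Why: Johnson–Claisen rearrangement, in which the chair [3,3] shift of ketene acetal 5 with the carbinol substituent equatorial should set the (E)-trisubstituted alkene and add the two-carbon ester arm.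

Step 3
Reactants: 6 ethyl (4E)-4,8-dimethylnona-4,8-dienoate
Product: 7 (4E)-4,8-dimethylnona-4,8-dienal
Conditions: i-Bu2AlH (1.05 equiv), CH2Cl2, −78 °C; then aq. KNaC4H4O6
Reagents that add atoms: none
Why: partial reduction of an unhindered ester with one equivalent of i-Bu2AlH at low temperature should stop at the aldehyde, the isolated alkenes being inert.

Step 4
Reactants: 7 (4E)-4,8-dimethylnona-4,8-dienal
Product: 8 ethyl (2Z,6E)-2,6,10-trimethylundeca-2,6,10-trienoate
Conditions: (CF3CH2O)2P(O)CH(Me)CO2Et, KN(SiMe3)2, 18-crown-6, THF, −78 °C; then 7, −78 °C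
Reagents that add atoms: ethyl 2-[bis(2,2,2-trifluoroethoxy)phosphoryl]propanoate, CCOC(=O)C(C)P(=O)(OCC(F)(F)F)OCC(F)(F)F
Why: Still–Gennari olefination, in which the electron-poor trifluoroethyl phosphonate with a dissociated potassium counter-ion eliminates under kinetic control and should give the (Z)-α-methyl enoate with the ester cis to the chain.

Step 5
Reactants: 9 2,4-dihydroxy-6-methylbenzaldehyde
Product: 10 4-formyl-3-hydroxy-5-methylphenyl 2,2-dimethylpropanoate
Conditions: PivCl (1.05 equiv), Et3N (1.2 equiv), CH2Cl2, −10 → 0 °C
Reagents that add atoms: pivaloyl chloride, CC(C)(C)C(=O)Cl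
Why: regioselective O-acylation, since the C2 hydroxyl is held in a hydrogen bond to the formyl group and the free, more acidic C4 hydroxyl should react alone.

Step 6
Reactants: 10 4-formyl-3-hydroxy-5-methylphenyl 2,2-dimethylpropanoate
Product: 11 3-hydroxy-4-(hydroxymethyl)-5-methylphenyl 2,2-dimethylpropanoate
Conditions: NaBH4, THF/MeOH (4:1), 0 °C; pH 7 buffer
Reagents that add atoms: none
Why: chemoselective borohydride reduction of the aldehyde, which the hindered aryl pivalate should survive at 0 °C.

Step 7
Reactants: 11 3-hydroxy-4-(hydroxymethyl)-5-methylphenyl 2,2-dimethylpropanoate; 8 ethyl (2Z,6E)-2,6,10-trimethylundeca-2,6,10-trienoate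
Product: 13 ethyl (2Z,6E)-9-[(2R)-7-(2,2-dimethylpropanoyloxy)-2,5-dimethyl-3,4-dihydro-2H-chromen-2-yl]-2,6-dimethylnona-2,6-dienoate, via o-quinone methide 12 (not isolated)
Conditions: IDPi acid HN[P(=NSO2CF3)(O2Ar*)]2 (5 mol %; enantiomer chosen for the 2R adduct), 5 Å MS, PhMe, −20 °C → rt; 11 (1.3 equiv) added slowly to 8 and catalyst
Reagents that add atoms: none
Why: Proposed new method: the strong, confined acid should ionise the benzylic C–OH of 11 (water to the sieves) to o-quinone methide 12, held O-protonated and hydrogen-bonded inside the chiral anion, whereupon the CH2 terminus of the 1,1-disubstituted alkene of 8 bonds to the exocyclic methide carbon (C4–C3) and the quinoid oxygen closes on the developing tertiary carbon (O1–C2) in an asynchronous, inverse-electron-demand hetero-Diels–Alder reaction. The closest known reaction types are the chiral phosphoric acid and imidodiphosphate catalysed [4+2] cycloadditions of in situ generated o-quinone methides with styrenes, enol ethers and tethered unactivated alkenes, and the thermal racemic cycloaddition of o-quinone methides with 1,1-dialkylethenes; what is new is enantiocontrol with a methide-unsubstituted o-quinone methide and a purely aliphatic alkene. Ring B (the dihydropyran) is closed by intermolecular [4+2] annulation, four atoms (O1, C8a, C4a, C4) from 12 and two (C2, C3) from the alkene, C–C bonding leading and C–O bonding completing the six-membered ring. The one new stereocentre, C2, is under catalyst control: the cleft must tell the methyl group from the long chain, which should point out of the pocket, so that a single enantioface of the alkene meets 12. Regiochemistry follows the polarity (nucleophilic CH2 to the electrophilic methide carbon, oxygen to the tertiary carbon), and among the three alkenes the enoate is deactivated by conjugation and the internal trisubstituted one is more hindered than the terminal methylidene. Only the ortho-quinone methide can form because the oxygen para to the benzylic carbon is acylated, and the pivalate also lowers the nucleophilicity of ring A against self-condensation.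

Step 8
Reactants: 13 ethyl (2Z,6E)-9-[(2R)-7-(2,2-dimethylpropanoyloxy)-2,5-dimethyl-3,4-dihydro-2H-chromen-2-yl]-2,6-dimethylnona-2,6-dienoate
Product: 14 (2Z,6E)-9-[(2R)-7-hydroxy-2,5-dimethyl-3,4-dihydro-2H-chromen-2-yl]-2,6-dimethylnona-2,6-dienoic acid
Conditions: LiOH·H2O (6 equiv), THF/MeOH/H2O (degassed), rt → 40 °C; then 1 M HCl, 0 °C, to pH 3
Reagents that add atoms: lithium hydroxide (aqueous), [Li+].[OH-]
Why: saponification should cleave the aryl pivalate and the conjugated ethyl ester in one operation, while the quaternary C2 centre cannot epimerise and mild base should leave both alkene geometries intact.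

**Compound list**

1 | 4-bromo-2-methylbut-1-ene | C=C(C)CCBr | starting material
2 | 2-methylprop-2-enal (methacrolein) | C=C(C)C=O | starting material
3 | (3-methylbut-3-en-1-yl)magnesium bromide | C=C(C)CC[Mg]Br | intermediate
4 | 2,6-dimethylhepta-1,6-dien-3-ol (racemic) | C=C(C)C(O)CCC(C)=C | intermediate
5 | 3-[(1-ethoxyethenyl)oxy]-2,6-dimethylhepta-1,6-diene (mixed ketene acetal) | C=C(OCC)OC(CCC(C)=C)C(C)=C | intermediate
6 | ethyl (4E)-4,8-dimethylnona-4,8-dienoate | CCOC(=O)CC/C(C)=C/CCC(C)=C | intermediate
7 | (4E)-4,8-dimethylnona-4,8-dienal | O=CCC/C(C)=C/CCC(C)=C | intermediate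
8 | ethyl (2Z,6E)-2,6,10-trimethylundeca-2,6,10-trienoate | C/C(=C/CC/C(C)=C/CCC(C)=C)C(=O)OCC | intermediate
9 | 2,4-dihydroxy-6-methylbenzaldehyde | Cc1cc(O)cc(O)c1C=O | starting material
10 | 4-formyl-3-hydroxy-5-methylphenyl 2,2-dimethylpropanoate | Cc1cc(OC(=O)C(C)(C)C)cc(O)c1C=O | intermediate
11 | 3-hydroxy-4-(hydroxymethyl)-5-methylphenyl 2,2-dimethylpropanoate | Cc1cc(OC(=O)C(C)(C)C)cc(O)c1CO | intermediate
12 | 5-methyl-4-methylidene-3-oxocyclohexa-1,5-dien-1-yl 2,2-dimethylpropanoate (o-quinone methide) | C=C1C(=O)C=C(OC(=O)C(C)(C)C)C=C1C | intermediate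
13 | ethyl (2Z,6E)-9-[(2R)-7-(2,2-dimethylpropanoyloxy)-2,5-dimethyl-3,4-dihydro-2H-chromen-2-yl]-2,6-dimethylnona-2,6-dienoate | C/C(=C/CC/C(C)=C/CC[C@]1(C)CCc2c(C)cc(OC(=O)C(C)(C)C)cc2O1)C(=O)OCC | intermediate
14 | (2Z,6E)-9-[(2R)-7-hydroxy-2,5-dimethyl-3,4-dihydro-2H-chromen-2-yl]-2,6-dimethylnona-2,6-dienoic acid | C/C(=C/CC/C(C)=C/CC[C@]1(C)CCc2c(C)cc(O)cc2O1)C(=O)O | target

Total step count: 8
Longest linear sequence: 6 steps (1, 2, 3, 4, 7, 8)

**Steps most likely to fail**

1. Step 7 (Proposed new method). What may go wrong: too little discrimination between the methyl group and the chain in the chiral cleft, so that enantioselectivity is low; self-condensation of the quinone methide; or acid-induced reaction at the internal alkene. Fallback with known chemistry, in which stereocontrol is replaced by resolution: setting out from 11 and 8, the two are heated without acid (PhCl, 150–170 °C, sealed tube). Thermal loss of water from the salicyl alcohol gives 12, and its uncatalysed [4+2] reaction with the methylidene group should give racemic ethyl (2Z,6E)-9-[7-(2,2-dimethylpropanoyloxy)-2,5-dimethyl-3,4-dihydro-2H-chromen-2-yl]-2,6-dimethylnona-2,6-dienoate F1. Preparative chromatography on a polysaccharide chiral stationary phase (amylose tris(3,5-dimethylphenylcarbamate)) should then divide F1 into 13, where the route is rejoined, and its enantiomer ethyl (2Z,6E)-9-[(2S)-7-(2,2-dimethylpropanoyloxy)-2,5-dimethyl-3,4-dihydro-2H-chromen-2-yl]-2,6-dimethylnona-2,6-dienoate F2, which is set aside. The configuration of the eluted enantiomers would have to be assigned, for example by circular dichroism against calculation.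

2. Step 4. What may go wrong: erosion of the kinetic Z-selectivity with the α-methyl phosphonate, giving E-enoate that is hard to remove, or enolisation of the aldehyde. Fallback: setting out from 7, iodo-olefination of the Stork–Zhao type with the ylide Ph3P=C(I)CH3 (made in the flask from ethyltriphenylphosphonium iodide with n-BuLi, I2 and NaN(SiMe3)2, THF, −78 °C) should give (2Z,6E)-2-iodo-6,10-dimethylundeca-2,6,10-triene F3. Ethoxycarbonylation under zerovalent palladium (Pd(PPh3)4, CO 1 atm, EtOH, Et3N, DMF, 60 °C) proceeds with retention of alkene geometry and comes back to the route at 8.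

3. Step 3. What may go wrong: over-reduction to the primary alcohol or incomplete conversion, leaving a mixture of three oxidation levels. Fallback: setting out from 6, complete reduction with LiAlH4 (Et2O, 0 °C) should give (4E)-4,8-dimethylnona-4,8-dien-1-ol F4. Dess–Martin oxidation (CH2Cl2, NaHCO3, rt) then comes back to the route at 7.

Further compounds
F1 | step 7 | racemic ethyl (2Z,6E)-9-[7-(2,2-dimethylpropanoyloxy)-2,5-dimethyl-3,4-dihydro-2H-chromen-2-yl]-2,6-dimethylnona-2,6-dienoate | C/C(=C/CC/C(C)=C/CCC1(C)CCc2c(C)cc(OC(=O)C(C)(C)C)cc2O1)C(=O)OCC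
F2 | step 7 | ethyl (2Z,6E)-9-[(2S)-7-(2,2-dimethylpropanoyloxy)-2,5-dimethyl-3,4-dihydro-2H-chromen-2-yl]-2,6-dimethylnona-2,6-dienoate | C/C(=C/CC/C(C)=C/CC[C@@]1(C)CCc2c(C)cc(OC(=O)C(C)(C)C)cc2O1)C(=O)OCC
F3 | step 4 | (2Z,6E)-2-iodo-6,10-dimethylundeca-2,6,10-triene | C/C(I)=C/CC/C(C)=C/CCC(C)=C
F4 | step 3 | (4E)-4,8-dimethylnona-4,8-dien-1-ol | OCCC/C(C)=C/CCC(C)=C
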